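**Assumption:** (2S)-Liquiritigenin (7,4'-dihydroxyflavanone, natural, from licorice) is purchased as the single enantiomer. Its C2 stereocenter has the same configuration as the target, (S) by CIP, and it is never touched. No new ring is formed in this route.

## Retrosynthetic overview
1. The target comes from a 3',5'-diallyl flavanone (**11**) by double cross-metathesis of the two allyl groups to prenyl groups with 2-methyl-2-butene.
2. The two ortho allyl groups on the B ring come from two successive aromatic Claisen [3,3] rearrangements of 4'-O-allyl ethers. Each is a key C–C bond-forming step, and each is followed by re-allylation of the liberated phenol.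
3. The 4'-OMe is installed by methylation after the second Claisen. The 7-OH is masked as its MOM ether throughout, and the flavanone (rings A and C) with its C2 stereocenter comes ready-made in (S)-liquiritigenin.

## Route

**Step 1**
Reactants: **1** (S)-liquiritigenin; **2** chloromethyl methyl ether (MOMCl)
Product: **3** (S)-7-O-MOM-liquiritigenin
Conditions: K2CO3 (1.1 equiv), acetone, 0 °C → rt, 3 h
Reagents that add atoms: MOMCl, COCCl
Why: The 7-OH is much more acidic (pKa about 7.5) than the 4'-OH (about 10), so one equivalent of base and electrophile gives selective Williamson-type MOM protection at O7. The stereocenter is not involved.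

**Step 2**
Reactants: **3**; **4** allyl bromide
Product: **5** (S)-4'-O-allyl-7-O-MOM-liquiritigenin
Conditions: K2CO3, acetone, reflux, 6 h
Reagents that add atoms: allyl bromide, C=CCBr
Why: Williamson etherification of the only free phenol. Mild carbonate in acetone avoids retro-oxa-Michael ring opening, so C2 is retained.

**Step 3**
Reactants: **5**
Product: **6** (S)-3'-allyl-4'-hydroxy-7-O-MOM-flavanone
Conditions: o-dichlorobenzene, 190 °C, sealed tube or microwave, 1 h
Reagents that add atoms: none
Why: Aromatic Claisen [3,3] rearrangement through a cyclohexadienone, then tautomerization to the phenol. The allyl group goes to the free ortho position, and neutral conditions leave C2 alone.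

**Step 4**
Reactants: **6**; **4** allyl bromide
Product: **7** (S)-3'-allyl-4'-O-allyl-7-O-MOM-flavanone
Conditions: K2CO3, acetone, reflux, 6 h
Reagents that add atoms: allyl bromide, C=CCBr
Why: Williamson O-allylation of the ortho-substituted phenol sets up the second Claisen.

**Step 5**
Reactants: **7**
Product: **8** (S)-3',5'-diallyl-4'-hydroxy-7-O-MOM-flavanone
Conditions: o-dichlorobenzene, 190 °C, sealed tube or microwave, 1–2 h
Reagents that add atoms: none
Why: A second aromatic Claisen [3,3] rearrangement. The allyl group goes to the remaining ortho position (C5'), since the para position is blocked by C2.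

**Step 6**
Reactants: **8**; **9** iodomethane
Product: **10** (S)-3',5'-diallyl-4'-methoxy-7-O-MOM-flavanone
Conditions: MeI, K2CO3, acetone, 50 °C (sealed), 12 h
Reagents that add atoms: MeI, CI
Why: SN2 O-methylation of the hindered 2,6-diallylphenoxide. The small electrophile and mild base leave the flavanone intact.

**Step 7**
Reactants: **10**
Product: **11** (S)-3',5'-diallyl-7-hydroxy-4'-methoxyflavanone
Conditions: ZnBr2, n-PrSH, CH2Cl2, 0 °C → rt, 15 min (degassed, dark)
Reagents that add atoms: none (the MOM group is lost as n-PrSCH2OMe)
Why: Mild Lewis-acid and thiol-assisted MOM cleavage. It is done at the allyl stage, before the acid-sensitive prenyl groups exist, and the short time and low temperature avoid ionization at C2.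

**Step 8**
Reactants: **11**; **12** 2-methyl-2-butene
Product: **13** (S)-abyssinone IV 4'-OMe ether (target)
Conditions: Hoveyda–Grubbs II (5 mol% + 5 mol%), 2-methyl-2-butene (40 equiv), 1,4-benzoquinone (10 mol%), CH2Cl2, 40 °C, 16 h
Reagents that add atoms: 2-methyl-2-butene, CC=C(C)C (supplies the =CMe2 terminus; propene is lost)
Why: Olefin cross-metathesis converts each terminal allyl arene to a prenyl arene. Excess trisubstituted alkene drives the exchange, and benzoquinone suppresses Ru–H isomerization. The reaction is neutral and remote from C2.

## Compound list
1 | (2S)-liquiritigenin, (S)-7,4'-dihydroxyflavanone | Oc1ccc([C@@H]2CC(=O)c3ccc(O)cc3O2)cc1 | starting material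
2 | chloromethyl methyl ether | COCCl | starting material
3 | (S)-7-O-MOM-liquiritigenin | Oc1ccc([C@@H]2CC(=O)c3ccc(OCOC)cc3O2)cc1 | intermediate
4 | allyl bromide | C=CCBr | starting material
5 | (S)-4'-O-allyl-7-O-MOM-flavanone | C=CCOc1ccc([C@@H]2CC(=O)c3ccc(OCOC)cc3O2)cc1 | intermediate
6 | (S)-3'-allyl-4'-hydroxy-7-O-MOM-flavanone | C=CCc1cc([C@@H]2CC(=O)c3ccc(OCOC)cc3O2)ccc1O | intermediate
7 | (S)-3'-allyl-4'-O-allyl-7-O-MOM-flavanone | C=CCOc1c(CC=C)cc([C@@H]2CC(=O)c3ccc(OCOC)cc3O2)cc1 | intermediate
8 | (S)-3',5'-diallyl-4'-hydroxy-7-O-MOM-flavanone | C=CCc1cc([C@@H]2CC(=O)c3ccc(OCOC)cc3O2)cc(CC=C)c1O | intermediate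
9 | iodomethane | CI | starting material
10 | (S)-3',5'-diallyl-4'-methoxy-7-O-MOM-flavanone | COc1c(CC=C)cc([C@@H]2CC(=O)c3ccc(OCOC)cc3O2)cc1CC=C | intermediate
11 | (S)-3',5'-diallyl-7-hydroxy-4'-methoxyflavanone | COc1c(CC=C)cc([C@@H]2CC(=O)c3ccc(O)cc3O2)cc1CC=C | intermediate
12 | 2-methyl-2-butene | CC=C(C)C | starting material
13 | abyssinone IV 4'-OMe ether | COc1c(CC=C(C)C)cc([C@@H]2CC(=O)c3ccc(O)cc3O2)cc1CC=C(C)C | target

## Totals
Total steps: 8. Longest linear sequence: 8.

## Three steps most likely to fail
1. **Step 8 (double cross-metathesis):** Incomplete bis-conversion, or allyl→propenyl isomerization, may leave mono-prenyl and propenyl by-products. Fallback: drop the metathesis. Install the aryl ethers as 1,1-dimethylpropargyl ethers (3-chloro-3-methylbut-1-yne, CuI, K2CO3), reduce with Lindlar catalyst to the 1,1-dimethylallyl ethers, and run the Claisen steps on those, which gives the normal prenyl groups directly.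
2. **Step 5 (second Claisen at 190 °C):** The hindered substrate may decompose, cyclize to a chroman, or racemize C2 by thermal retro-oxa-Michael opening. Fallback: do all B-ring work on achiral 4-hydroxybenzaldehyde, giving 3,5-diprenyl-4-methoxybenzaldehyde by the same Claisen/methylation sequence. Then build the flavanone by Claisen–Schmidt condensation with 2,4-dihydroxyacetophenone and oxa-Michael closure, and separate the (S) enantiomer by preparative chiral-phase HPLC.
3. **Step 7 (MOM removal):** Lewis-acid and thiol conditions might cause thiol-ene addition to the allyl groups or ionization of the electron-rich benzylic ether at C2. Fallback: carry the 7-OH as a TBDPS ether instead of MOM (silylation in place of Step 1, with the same downstream steps) and remove it at the end with buffered TBAF/AcOH, avoiding acid altogether.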